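The route cuts the benzylic C7–O bond, not C7–C8 or C8–O. Ring A has a free 4-OH para to C7, flanked by two OMe groups. The 7-deoxy phenol, which holds only the C8 stereocentre, can therefore be dearomatized with Ag2O to its p-quinone methide. A boronic acid clipped to C9–OH then hands an oxygen to C7 from the C9 face, anti to the bulky 2,6-dimethoxyaryloxy group on C8, and ring A rearomatizes. One late operation without protecting groups thus turns C7–H into C7–OH and sets the erythro (7R,8S) relation. The precursor is assembled from an aryl Grignard reagent, (S)-benzyl glycidyl ether and 4-allyl-2,6-dimethoxyphenol.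

Key step: step 6

Remark on the chemistry: CIP analysis of the given SMILES gives 7R,8S, which is erythro (C7–OH and C8–OAr anti in the zigzag drawing). Neolignan numbering is used: ring A = 4-hydroxy-3,5-dimethoxyphenyl on C7, C8 carries the O–ring B ether, C9 = CH2OH. Compounds 1, 3 and 6 are taken as commercial.

Step 1
Reactants: 1 4-bromo-2,6-dimethoxyphenol
Product: 2 5-bromo-2-(benzyloxy)-1,3-dimethoxybenzene
Conditions: BnBr, K2CO3, DMF, rt
Reagents that add atoms: benzyl bromide, BrCc1ccccc1
Why: A Williamson ether synthesis on the acidic phenol masks the ring A OH so that the aryl bromide can be metalated, and no stereocentre is involved.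

Step 2
Reactants: 2 5-bromo-2-(benzyloxy)-1,3-dimethoxybenzene; 3 (S)-benzyl glycidyl ether
Product: 5 (S)-1-(benzyloxy)-3-[4-(benzyloxy)-3,5-dimethoxyphenyl]propan-2-ol, via arylmagnesium bromide 4 (not isolated)
Conditions: Mg, THF, reflux; then CuI (10 mol %), 3, THF, −30 to 0 °C; H2O
Reagents that add atoms: magnesium, [Mg] (stays only in 4)
Why: The copper-catalysed opening of a terminal epoxide by an aryl Grignard reagent occurs at the unhindered CH2, so the C–O stereocentre of 3 passes unchanged into C8 of 5 (S).

Step 3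
Reactants: 5 (S)-1-(benzyloxy)-3-[4-(benzyloxy)-3,5-dimethoxyphenyl]propan-2-ol; 6 4-allyl-2,6-dimethoxyphenol
Product: 7 (R)-2-(benzyloxy)-5-{3-(benzyloxy)-2-[2,6-dimethoxy-4-(prop-2-enyl)phenoxy]propyl}-1,3-dimethoxybenzene
Conditions: PPh3, DIAD, THF, 0 °C to rt
Reagents that add atoms: none
Why: In this Mitsunobu etherification phenol 6 displaces the alkoxyphosphonium group by SN2 with inversion, which puts C8 into its final spatial arrangement, and since C7 is still a CH2 there is no neighbouring oxygen to protect or to take part.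

Step 4
Reactants: 7 (R)-2-(benzyloxy)-5-{3-(benzyloxy)-2-[2,6-dimethoxy-4-(prop-2-enyl)phenoxy]propyl}-1,3-dimethoxybenzene
Product: 9 (R)-3-[4-({1-(benzyloxy)-3-[4-(benzyloxy)-3,5-dimethoxyphenyl]propan-2-yl}oxy)-3,5-dimethoxyphenyl]propan-1-ol, via B-alkyl-9-BBN adduct 8 (not isolated)
Conditions: 9-BBN, THF, 0 °C to rt; then NaOH, H2O2, 0 °C to rt
Reagents that add atoms: 9-BBN, [H]B1C2CCCC1CCC2 (boron cage stays only in 8); hydrogen peroxide, OO
Why: Anti-Markovnikov hydroboration–oxidation of the only alkene with the bulky borane unmasks the 3-hydroxypropyl chain of ring B, while all ethers and C8 stay untouched.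

Step 5
Reactants: 9 (R)-3-[4-({1-(benzyloxy)-3-[4-(benzyloxy)-3,5-dimethoxyphenyl]propan-2-yl}oxy)-3,5-dimethoxyphenyl]propan-1-ol
Product: 10 (R)-4-{3-hydroxy-2-[4-(3-hydroxypropyl)-2,6-dimethoxyphenoxy]propyl}-2,6-dimethoxyphenol
Conditions: H2 (1 atm), Pd/C, EtOH–EtOAc, rt
Reagents that add atoms: none
Why: Catalytic hydrogenolysis cleaves both benzyl ethers at once, whereas the C8–O bond is homobenzylic and the O–ring B bond is an aryl C–O bond, so both should survive.

Step 6
Reactants: 10 (R)-4-{3-hydroxy-2-[4-(3-hydroxypropyl)-2,6-dimethoxyphenoxy]propyl}-2,6-dimethoxyphenol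
Product: 13 (1R,2S)-1-(4-hydroxy-3,5-dimethoxyphenyl)-2-[4-(3-hydroxypropyl)-2,6-dimethoxyphenoxy]propane-1,3-diol, via p-quinone methide 11 (not isolated), via cyclic phenylboronate 12 (not isolated)
Conditions: Ag2O, 4 Å MS, CH2Cl2, rt, dark; filter; PhB(OH)2, i-Pr2NEt (20 mol %), 4 Å MS, CH2Cl2, rt; then pinacol, rt
Reagents that add atoms: phenylboronic acid, OB(O)c1ccccc1 (supplies the C7 oxygen; B and Ph stay only in 12)
Why: Proposed new method: Ag2O removes two electrons and two protons from the 4-OH/C7–H pair of ring A (phenoxyl radical, then disproportionation), which is the known oxidation of 2,6-disubstituted 4-alkylphenols to p-quinone methides and leaves ring B (no free OH) and both primary alcohols alone, so only the trapping of 11 is new. PhB(OH)2 esterifies C9–OH reversibly, the hindered amine raises the hemiester to a boronate, and its B–OH oxygen adds to C7 in a 1,6-addition driven by rearomatization of ring A; the closest known reaction types are the amine-promoted intramolecular oxa-Michael addition of boronic acid hemiesters of hydroxy enones and the addition of water to β-aryl ether quinone methides. The 1,3,2-dioxaborinane ring of 12 closes in the 6-exo-trig mode through a chair. C7 is controlled by C8: allylic 1,3-strain with C2–H/C6–H of ring A puts C8–H in the plane of the quinone methide, C9 and the 2,6-dimethoxyaryloxy group then lie on opposite faces, and the tether can reach C7 only from the C9 face, anti to the C8–O bond (Felkin–Anh sense), which places aryl and aryloxy groups both equatorial and gives 7R, i.e. erythro. The step needs closure to outrun tautomerization of 11 to the enol ether and untethered hydration, which intramolecularity, molecular sieves and removal of the silver before the boronic acid is added (no second oxidation) should secure, and any cis boronate can revert through the phenolate to 11 and drain to the trans isomer. Pinacol then takes the boron off under neutral conditions, so that the acid- and base-labile p-hydroxybenzylic C7–O bond and C8 are not disturbed.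

Compound list
1 | 4-bromo-2,6-dimethoxyphenol | COc1cc(Br)cc(OC)c1O | starting material
2 | 5-bromo-2-(benzyloxy)-1,3-dimethoxybenzene | COc1cc(Br)cc(OC)c1OCc1ccccc1 | intermediate
3 | (S)-benzyl glycidyl ether | C1O[C@@H]1COCc2ccccc2 | starting material
4 | [4-(benzyloxy)-3,5-dimethoxyphenyl]magnesium bromide | COc1cc([Mg]Br)cc(OC)c1OCc1ccccc1 | intermediate
5 | (S)-1-(benzyloxy)-3-[4-(benzyloxy)-3,5-dimethoxyphenyl]propan-2-ol | COc1cc(C[C@H](O)COCc2ccccc2)cc(OC)c1OCc3ccccc3 | intermediate
6 | 4-allyl-2,6-dimethoxyphenol | C=CCc1cc(OC)c(O)c(OC)c1 | starting material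
7 | (R)-2-(benzyloxy)-5-{3-(benzyloxy)-2-[2,6-dimethoxy-4-(prop-2-enyl)phenoxy]propyl}-1,3-dimethoxybenzene | COc1cc(C[C@H](COCc2ccccc2)Oc3c(OC)cc(CC=C)cc3OC)cc(OC)c1OCc4ccccc4 | intermediate
8 | B-alkyl-9-BBN adduct of 7 (9-borabicyclo[3.3.1]nonan-9-yl on the terminal carbon of the former allyl group, C8 R) | COc1cc(C[C@H](COCc2ccccc2)Oc3c(OC)cc(CCCB5C6CCCC5CCC6)cc3OC)cc(OC)c1OCc4ccccc4 | intermediate
9 | (R)-3-[4-({1-(benzyloxy)-3-[4-(benzyloxy)-3,5-dimethoxyphenyl]propan-2-yl}oxy)-3,5-dimethoxyphenyl]propan-1-ol | COc1cc(C[C@H](COCc2ccccc2)Oc3c(OC)cc(CCCO)cc3OC)cc(OC)c1OCc4ccccc4 | intermediate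
10 | (R)-4-{3-hydroxy-2-[4-(3-hydroxypropyl)-2,6-dimethoxyphenoxy]propyl}-2,6-dimethoxyphenol (7-deoxy target) | COc1cc(C[C@H](CO)Oc2c(OC)cc(CCCO)cc2OC)cc(OC)c1O | intermediate
11 | (R)-4-{3-hydroxy-2-[4-(3-hydroxypropyl)-2,6-dimethoxyphenoxy]propylidene}-2,6-dimethoxycyclohexa-2,5-dien-1-one | COC1=CC(=C[C@H](CO)Oc2c(OC)cc(CCCO)cc2OC)C=C(OC)C1=O | intermediate
12 | (4R,5S)-4-(4-hydroxy-3,5-dimethoxyphenyl)-5-[4-(3-hydroxypropyl)-2,6-dimethoxyphenoxy]-2-phenyl-1,3,2-dioxaborinane (trans) | COc1cc([C@H]2OB(c3ccccc3)OC[C@@H]2Oc4c(OC)cc(CCCO)cc4OC)cc(OC)c1O | intermediate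
13 | (1R,2S)-1-(4-hydroxy-3,5-dimethoxyphenyl)-2-[4-(3-hydroxypropyl)-2,6-dimethoxyphenoxy]propane-1,3-diol (erythro, 7R,8S) | COc1cc([C@@H](O)[C@H](CO)Oc2c(OC)cc(CCCO)cc2OC)cc(OC)c1O | target

Total step count: 6. Longest linear sequence: 6 steps (1 to 13).

Steps most likely to fail

Step 6 (bears the label). Closure of the boronate tether may be too slow. Base-induced tautomerization of the quinone methide to the enol ether, loss of formaldehyde from C9, or untethered addition of traces of water with lower facial selectivity could then take over. The fallback uses known chemistry, sets out from 10 and comes back at 13. Quinone methide 11 is made with Ag2O as before and freed from silver. It is then hydrated intermolecularly in dioxane–water at about pH 3 to 4, which is the known acid-catalysed 1,6-addition of water to β-aryl ether quinone methides. The tether is given up, and only the bulky aryloxy group on C8 shields one face. Compound 13 should prevail, and the threo (7S,8S) epimer F1 has to be removed by chromatography.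

Step 3. Substitution by the doubly ortho-substituted phenol may be slow. Elimination to the cinnamyl ether, or participation of the electron-rich ring A (phenonium pathway) with erosion of the inversion, may then compete. The fallback moves the substitution to a carbonyl-activated carbon, where ionization is suppressed and SN2 is fast. It sets out from 2 (through 4) and comes back at 7.
- Grignard reagent 4 opens methyl (S)-glycidate at C3 under CuI catalysis at low temperature to give methyl (S)-3-[4-(benzyloxy)-3,5-dimethoxyphenyl]-2-hydroxypropanoate F2.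
- Tf2O and 2,6-lutidine give the (S)-triflate F3.
- The potassium salt of 6 displaces the triflate with inversion to give the methyl (R)-2-aryloxy ester F4.
- LiAlH4 reduces the ester to the (R)-2-aryloxypropan-1-ol F5.
- NaH and BnBr convert F5 into 7.

Step 2. Formation of the electron-rich arylmagnesium reagent may be sluggish, or the epoxide may be opened by magnesium bromide to a halohydrin. The fallback builds the same C7–C8–C9 unit from an allyl arene and takes the stereocentre from a kinetic resolution. It sets out from 6 and comes back at 5.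
- Benzylation (BnBr, K2CO3) gives 5-allyl-2-(benzyloxy)-1,3-dimethoxybenzene F6.
- mCPBA gives the racemic 2-(arylmethyl)oxirane F7.
- Hydrolytic kinetic resolution with the chiral Co(salen) enantiomer that consumes the (R)-epoxide leaves the (S)-epoxide F8 beside the (R)-diol F9.
- Sodium benzyl oxide opens F8 at the terminal carbon to give 5.

Further compounds
F1 | step 6 | (1S,2S)-1-(4-hydroxy-3,5-dimethoxyphenyl)-2-[4-(3-hydroxypropyl)-2,6-dimethoxyphenoxy]propane-1,3-diol (threo epimer) | COc1cc([C@H](O)[C@H](CO)Oc2c(OC)cc(CCCO)cc2OC)cc(OC)c1O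
F2 | step 3 | methyl (S)-3-[4-(benzyloxy)-3,5-dimethoxyphenyl]-2-hydroxypropanoate | COC(=O)[C@@H](O)Cc1cc(OC)c(OCc2ccccc2)c(OC)c1
F3 | step 3 | methyl (S)-3-[4-(benzyloxy)-3,5-dimethoxyphenyl]-2-{[(trifluoromethyl)sulfonyl]oxy}propanoate | COC(=O)[C@@H](OS(=O)(=O)C(F)(F)F)Cc1cc(OC)c(OCc2ccccc2)c(OC)c1
F4 | step 3 | methyl (R)-3-[4-(benzyloxy)-3,5-dimethoxyphenyl]-2-[2,6-dimethoxy-4-(prop-2-enyl)phenoxy]propanoate | COC(=O)[C@H](Oc2c(OC)cc(CC=C)cc2OC)Cc1cc(OC)c(OCc3ccccc3)c(OC)c1
F5 | step 3 | (R)-3-[4-(benzyloxy)-3,5-dimethoxyphenyl]-2-[2,6-dimethoxy-4-(prop-2-enyl)phenoxy]propan-1-ol | OC[C@H](Oc2c(OC)cc(CC=C)cc2OC)Cc1cc(OC)c(OCc3ccccc3)c(OC)c1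
F6 | step 2 | 5-allyl-2-(benzyloxy)-1,3-dimethoxybenzene | C=CCc1cc(OC)c(OCc2ccccc2)c(OC)c1
F7 | step 2 | racemic 2-{[4-(benzyloxy)-3,5-dimethoxyphenyl]methyl}oxirane | COc1cc(CC2CO2)cc(OC)c1OCc3ccccc3
F8 | step 2 | (S)-2-{[4-(benzyloxy)-3,5-dimethoxyphenyl]methyl}oxirane | COc1cc(C[C@H]2CO2)cc(OC)c1OCc3ccccc3
F9 | step 2 | (R)-3-[4-(benzyloxy)-3,5-dimethoxyphenyl]propane-1,2-diol | COc1cc(C[C@@H](O)CO)cc(OC)c1OCc2ccccc2
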